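The 11-membered carbocycle (ring numbered from the quaternary carbon C1 through C2=C3 to C11) is closed at C4–C5, the bond between the acyloxy carbinol and the tertiary carbinol. The plan exploits two features: C5 is the γ-carbon of the C8 ketone through the E-C6=C7 alkene, hence a vinylogous enolate position, and C4 can be an enal carbonyl that cannot enolise because C1 is quaternary. An intramolecular vinylogous aldol reaction templated by aluminium tris(2,6-diphenylphenoxide) (ATPH) therefore joins the two most hindered ring atoms, sets both carbinol stereocentres and the E-enone in one operation. The precursor is an open-chain enal–dienone built from geraniol, a lactate-derived Weinreb amide and a propargyl ether.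

Key step: step 17

Locants used below: C9 carries C18H2–O; the side chain on C1 is C12H2–C13H2–C14H(O)–C15(CH3)=C16H2; O4, O5 and O8 sit on C4, C5 and C8.
Remark: 6 and both enantiomers of the Shi ketone are taken as purchasable; the senses of the two catalyst-controlled steps (5 and 6) are assigned by analogy with close substrates and would be confirmed on the first intermediates.

Step 1
Reactants: 1 ethyl (S)-lactate
Product: 2 ethyl (2S)-2-(triethylsilyloxy)propanoate
Conditions: Et3SiCl, imidazole, CH2Cl2, 0 °C to rt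
Reagents that add atoms: chlorotriethylsilane, CC[Si](Cl)(CC)CC
Why: Standard silylation of the secondary alcohol; the lactate stereocentre only keeps 21–23 single diastereomers, since it becomes planar in step 17.

Step 2
Reactants: 2 ethyl (2S)-2-(triethylsilyloxy)propanoate; 3 diethyl [2-(methoxy(methyl)amino)-2-oxoethyl]phosphonate
Product: 5 (2E,4S)-N-methoxy-N-methyl-4-(triethylsilyloxy)pent-2-enamide, via (2S)-2-(triethylsilyloxy)propanal 4 (not isolated)
Conditions: i-Bu2AlH (1.05 equiv), CH2Cl2, −78 °C; then sodium salt of 3 (from 3, NaH, THF), −78 °C to rt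
Reagents that add atoms: none
Why: Half-reduction gives the aluminium hemiacetal, which is olefinated in the same flask (Horner–Wadsworth–Emmons reaction) to the E-enamide, so the epimerisable α-silyloxy aldehyde is never isolated.

Step 3
Reactants: 6 4-methoxybenzyl propargyl ether
Product: 7 (E)-2-[3-(4-methoxybenzyloxy)prop-1-en-1-yl]-4,4,5,5-tetramethyl-1,3,2-dioxaborolane
Conditions: pinacolborane (1.2 equiv), Cp2Zr(H)Cl (5 mol %), Et3N (10 mol %), neat, 60 °C
Reagents that add atoms: pinacolborane, [H]B1OC(C)(C)C(C)(C)O1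
Why: Zirconium-catalysed syn-hydroboration of the terminal alkyne places boron at the terminus and gives the E-alkenylboronate.

Step 4
Reactants: 8 geraniol
Product: 9 geranyl diethyl phosphate
Conditions: (EtO)2P(O)Cl, Et3N, DMAP (cat.), CH2Cl2, 0 °C
Reagents that add atoms: diethyl chlorophosphate, CCOP(=O)(Cl)OCC
Why: Phosphorylation of the primary allylic alcohol installs the leaving group for copper-catalysed SN2′ substitution without touching the E-alkene.

Step 5
Reactants: 9 geranyl diethyl phosphate; 7 (E)-alkenylboronate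
Product: 10 (2E,4S)-4-ethenyl-1-(4-methoxybenzyloxy)-4,8-dimethylnona-2,7-diene
Conditions: CuCl (5 mol %), chiral sulfonate-bearing imidazolinium salt (NHC precursor, 5.5 mol %), NaOMe (1.5 equiv), THF, 60 °C
Reagents that add atoms: none
Why: NHC–copper-catalysed enantioselective allylic substitution: the alkenylcopper formed by B-to-Cu transmetalation adds SN2′ to the E-allylic phosphate and creates quaternary C1 (S) under catalyst control (ligand enantiomer chosen for this sense), the boronate geometry being carried into E-C2=C3.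

Step 6
Reactants: 10 (2E,4S)-4-ethenyl-1-(4-methoxybenzyloxy)-4,8-dimethylnona-2,7-diene
Product: 11 (3S)-3-[(3S,4E)-3-ethenyl-6-(4-methoxybenzyloxy)-3-methylhex-4-en-1-yl]-2,2-dimethyloxirane
Conditions: L-fructose-derived enantiomer of the Shi ketone (30 mol %), KHSO5 (as 2KHSO5·KHSO4·K2SO4, 1.4 equiv), K2CO3, Bu4NHSO4 (cat.), MeCN/CH2(OMe)2/aq. Na2B4O7 buffer, 0 °C
Reagents that add atoms: potassium peroxymonosulfate, [K+].[O-]S(=O)(=O)OO
Why: Shi epoxidation: the chiral dioxirane attacks the electron-rich trisubstituted C14=C15 alkene rather than the vinyl group or the hindered, inductively deactivated C2=C3 alkene, and the ketone enantiomer sets C14 as S (reagent control).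

Step 7
Reactants: 11 epoxide
Product: 12 (3S,6S,7E)-6-ethenyl-9-(4-methoxybenzyloxy)-2,6-dimethylnona-1,7-dien-3-ol
Conditions: diethylaluminium 2,2,6,6-tetramethylpiperidide (from lithium 2,2,6,6-tetramethylpiperidide and Et2AlCl, 4 equiv), benzene, 0 °C
Reagents that add atoms: none
Why: Aluminium amide-promoted epoxide-to-allylic-alcohol isomerisation: syn-removal of a methyl proton opens the C15–O bond regioselectively, and the C14–O bond is untouched, so C14 stays S.

Step 8
Reactants: 12 allylic alcohol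
Product: 13 tert-butyldimethylsilyl ether of 12 (O14-TBS)
Conditions: t-BuMe2SiCl, imidazole, DMF, rt
Reagents that add atoms: tert-butyldimethylsilyl chloride, CC(C)(C)[Si](C)(C)Cl
Why: Silylation of the secondary allylic alcohol protects O14 for the organometallic steps.

Step 9
Reactants: 13 silyl ether
Product: 14 (3S,4E)-3-[(3S)-3-(tert-butyldimethylsilyloxy)-4-methylpent-4-en-1-yl]-6-(4-methoxybenzyloxy)-3-methylhex-4-enal
Conditions: PdCl2(PhCN)2 (12 mol %), CuCl2·2H2O (12 mol %), AgNO2 (6 mol %), t-BuOH/MeNO2 15:1, O2 (1 atm), rt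
Reagents that add atoms: oxygen, O=O
Why: Nitrite-modified aldehyde-selective Wacker oxidation functionalises the terminal carbon of the vinyl group on quaternary C1, while the 1,1-disubstituted and internal alkenes should react far more slowly.

Step 10
Reactants: 14 aldehyde
Product: 15 (4S,5E)-1,1-dibromo-4-[(3S)-3-(tert-butyldimethylsilyloxy)-4-methylpent-4-en-1-yl]-7-(4-methoxybenzyloxy)-4-methylhepta-1,5-diene
Conditions: CBr4, PPh3, CH2Cl2, 0 °C
Reagents that add atoms: carbon tetrabromide, BrC(Br)(Br)Br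
Why: First stage of the Corey–Fuchs reaction, a Wittig-type dibromo-olefination of the aldehyde that adds C9.

Step 11
Reactants: 15 dibromoalkene
Product: 17 (5S,6E)-5-[(3S)-3-(tert-butyldimethylsilyloxy)-4-methylpent-4-en-1-yl]-8-(4-methoxybenzyloxy)-5-methyloct-6-en-2-yn-1-ol, via lithium acetylide 16 (not isolated)
Conditions: n-BuLi (2.2 equiv), THF, −78 °C; then (CH2O)n, −78 °C to rt; then H2O
Reagents that add atoms: formaldehyde (as paraformaldehyde), C=O
Why: Second stage of the Corey–Fuchs reaction: elimination and Br–Li exchange give the lithium acetylide, which adds to formaldehyde to install C18.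

Step 12
Reactants: 17 propargylic alcohol
Product: 18 (2Z,5S,6E)-5-[(3S)-3-(tert-butyldimethylsilyloxy)-4-methylpent-4-en-1-yl]-8-(4-methoxybenzyloxy)-5-methyl-2-(tributylstannyl)octa-2,6-dien-1-ol
Conditions: [Cp*RuCl]4 (2.5 mol %), Bu3SnH (1.1 equiv), CH2Cl2, rt
Reagents that add atoms: tributyltin hydride, CCCC[SnH](CCCC)CCCC
Why: Hydroxyl-directed ruthenium-catalysed trans-hydrostannation puts tin on the alkyne carbon next to the carbinol (C9) and hydrogen anti on C10, so tin (later C8) is cis to C11, as the Z-C9=C10 alkene requires.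

Step 13
Reactants: 18 stannyl allylic alcohol
Product: 19 tert-butyldimethylsilyl ether of 18 (O18-TBS)
Conditions: t-BuMe2SiCl, imidazole, DMF, rt
Reagents that add atoms: tert-butyldimethylsilyl chloride, CC(C)(C)[Si](C)(C)Cl
Why: Silylation of the primary allylic alcohol, so that only O4 is freed and oxidised later.

Step 14
Reactants: 19 vinylstannane; 5 (2E,4S)-N-methoxy-N-methyl-4-(triethylsilyloxy)pent-2-enamide
Product: 21 (2S,3E,6Z,9S,10E)-9-[(3S)-3-(tert-butyldimethylsilyloxy)-4-methylpent-4-en-1-yl]-6-[(tert-butyldimethylsilyloxy)methyl]-12-(4-methoxybenzyloxy)-9-methyl-2-(triethylsilyloxy)dodeca-3,6,10-trien-5-one, via vinyllithium 20 (not isolated)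
Conditions: n-BuLi (1.05 equiv), THF, −78 °C; then 5, −78 to −40 °C; then H2O
Reagents that add atoms: none
Why: Tin–lithium exchange with retention of alkene geometry, then acylation by the Weinreb amide, whose chelated tetrahedral adduct prevents over-addition; this forms C8–C9 and the cross-conjugated dienone.

Step 15
Reactants: 21 dienone PMB ether
Product: 22 (2S,3E,6Z,9S,10E)-9-[(3S)-3-(tert-butyldimethylsilyloxy)-4-methylpent-4-en-1-yl]-6-[(tert-butyldimethylsilyloxy)methyl]-12-hydroxy-9-methyl-2-(triethylsilyloxy)dodeca-3,6,10-trien-5-one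
Conditions: DDQ (1.3 equiv), CH2Cl2/pH 7 buffer 10:1, 0 °C
Reagents that add atoms: none
Why: Oxidative cleavage of the 4-methoxybenzyl ether through its benzylic oxocarbenium ion leaves the silyl ethers and the dienone intact.

Step 16
Reactants: 22 allylic alcohol
Product: 23 (2E,4S,6Z,9E,11S)-4-[(3S)-3-(tert-butyldimethylsilyloxy)-4-methylpent-4-en-1-yl]-7-[(tert-butyldimethylsilyloxy)methyl]-4-methyl-8-oxo-11-(triethylsilyloxy)dodeca-2,6,9-trienal
Conditions: MnO2 (20 equiv), CH2Cl2, rt
Reagents that add atoms: none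
Why: MnO2 oxidises only the free allylic alcohol and gives the E-enal, which cannot enolise because C1 is quaternary.

Step 17
Reactants: 23 enal–dienone
Product: 25 (2Z,5S,6E,8R,9R,10E)-8-hydroxy-5-[(3S)-3-(tert-butyldimethylsilyloxy)-4-methylpent-4-en-1-yl]-2-[(tert-butyldimethylsilyloxy)methyl]-5,9-dimethyl-9-(triethylsilyloxy)cycloundeca-2,6,10-trien-1-one, via ATPH-bound lithium dienolate 24 (not isolated)
Conditions: Al(OC6H3-2,6-Ph2)3 (ATPH, 2.5 equiv), toluene, −78 °C; LiN(i-Pr)2 (1.5 equiv), THF, −78 to −45 °C, 2 mM; then H2O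
Reagents that add atoms: none
Why: ATPH binds both carbonyl oxygens, LiN(i-Pr)2 then removes H5, the E-γ proton of the C8 ketone that lies outside the aluminium pocket (α-C7 and the Z-γ′ protons at C11 lie inside it), and the resulting aluminium dienolate adds through C5 to the ATPH-activated aldehyde carbon C4. The closest known reaction type is the ATPH-mediated vinylogous aldol reaction of enones and enoates with aldehydes, including its ring-closing use for macrolactones. The ring closes by 11-exo-trig 1,2-addition, because attack through C7 would give a 9-membered ring holding the E-C2=C3 alkene and conjugate addition at C2 is blocked by quaternary C1. The s-trans dienolate gives E-C6=C7, and since ring closure forces the enal and dienolate planes to stack (gauche C3–C4–C5–C6), the open transition state with the ATPH-bound O4 antiperiplanar to the bulky O5 silyl ether leads to the syn (4R*,5R*) pair. The absolute sense relative to C1 (4R,5R with 1S) is expected from the fold that keeps the larger C12 chain of C1 on the outer face of the closing ring, and this is the least secure element of the step. The step needs γ- over α- and γ′-regioselectivity, 1,2-addition and facial control, which are secured by the ATPH shielding, the non-enolisable hindered enal and the rigid framework in which nine of the eleven ring atoms are sp2.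

Step 18
Reactants: 25 macrocyclic alcohol; 26 3-methylbut-2-enoyl chloride
Product: 27 O4-(3-methylbut-2-enoyl) ester of 25
Conditions: 26 (3 equiv), pyridine, DMAP (0.2 equiv), CH2Cl2, 0 °C to rt
Reagents that add atoms: none
Why: DMAP-catalysed acylation of the only free hydroxyl group (O4); pyridine rather than a trialkylamine is used to avoid deconjugation of the senecioyl group through a vinylketene.

Step 19
Reactants: 27 tris-silyl ether ester
Product: 28 CNP0311723.1
Conditions: HF·pyridine, pyridine, THF, 0 °C to rt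
Reagents that add atoms: none
Why: Fluoride cleavage of the tertiary triethylsilyl and the two tert-butyldimethylsilyl ethers under buffered acidic conditions, which avoids base-induced acyl migration or retro-aldol cleavage.

Compound list
1 | ethyl (S)-lactate | CCOC(=O)[C@H](C)O | starting material
2 | ethyl (2S)-2-(triethylsilyloxy)propanoate | CCOC(=O)[C@H](C)O[Si](CC)(CC)CC | intermediate
3 | diethyl [2-(methoxy(methyl)amino)-2-oxoethyl]phosphonate | CCOP(=O)(CC(=O)N(C)OC)OCC | starting material
4 | (2S)-2-(triethylsilyloxy)propanal | O=C[C@H](C)O[Si](CC)(CC)CC | intermediate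
5 | (2E,4S)-N-methoxy-N-methyl-4-(triethylsilyloxy)pent-2-enamide | CON(C)C(=O)/C=C/[C@H](C)O[Si](CC)(CC)CC | intermediate
6 | 4-methoxybenzyl propargyl ether | C#CCOCc1ccc(OC)cc1 | starting material
7 | (E)-2-[3-(4-methoxybenzyloxy)prop-1-en-1-yl]-4,4,5,5-tetramethyl-1,3,2-dioxaborolane | COc1ccc(COC/C=C/B2OC(C)(C)C(C)(C)O2)cc1 | intermediate
8 | geraniol | CC(C)=CCC/C(C)=C/CO | starting material
9 | geranyl diethyl phosphate | CC(C)=CCC/C(C)=C/COP(=O)(OCC)OCC | intermediate
10 | (2E,4S)-4-ethenyl-1-(4-methoxybenzyloxy)-4,8-dimethylnona-2,7-diene | CC(C)=CCC[C@](C=C)(C)/C=C/COCc1ccc(OC)cc1 | intermediate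
11 | (3S)-3-[(3S,4E)-3-ethenyl-6-(4-methoxybenzyloxy)-3-methylhex-4-en-1-yl]-2,2-dimethyloxirane | CC1(C)O[C@H]1CC[C@](C=C)(C)/C=C/COCc1ccc(OC)cc1 | intermediate
12 | (3S,6S,7E)-6-ethenyl-9-(4-methoxybenzyloxy)-2,6-dimethylnona-1,7-dien-3-ol | C=C(C)[C@@H](O)CC[C@](C=C)(C)/C=C/COCc1ccc(OC)cc1 | intermediate
13 | tert-butyldimethylsilyl ether of 12 | C=C(C)[C@@H](O[Si](C)(C)C(C)(C)C)CC[C@](C=C)(C)/C=C/COCc1ccc(OC)cc1 | intermediate
14 | (3S,4E)-3-[(3S)-3-(tert-butyldimethylsilyloxy)-4-methylpent-4-en-1-yl]-6-(4-methoxybenzyloxy)-3-methylhex-4-enal | C=C(C)[C@@H](O[Si](C)(C)C(C)(C)C)CC[C@](CC=O)(C)/C=C/COCc1ccc(OC)cc1 | intermediate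
15 | (4S,5E)-1,1-dibromo-4-[(3S)-3-(tert-butyldimethylsilyloxy)-4-methylpent-4-en-1-yl]-7-(4-methoxybenzyloxy)-4-methylhepta-1,5-diene | C=C(C)[C@@H](O[Si](C)(C)C(C)(C)C)CC[C@](CC=C(Br)Br)(C)/C=C/COCc1ccc(OC)cc1 | intermediate
16 | lithium acetylide from 15 (C9-lithio alkyne) | C=C(C)[C@@H](O[Si](C)(C)C(C)(C)C)CC[C@](CC#C[Li])(C)/C=C/COCc1ccc(OC)cc1 | intermediate
17 | (5S,6E)-5-[(3S)-3-(tert-butyldimethylsilyloxy)-4-methylpent-4-en-1-yl]-8-(4-methoxybenzyloxy)-5-methyloct-6-en-2-yn-1-ol | C=C(C)[C@@H](O[Si](C)(C)C(C)(C)C)CC[C@](CC#CCO)(C)/C=C/COCc1ccc(OC)cc1 | intermediate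
18 | (2Z,5S,6E)-5-[(3S)-3-(tert-butyldimethylsilyloxy)-4-methylpent-4-en-1-yl]-8-(4-methoxybenzyloxy)-5-methyl-2-(tributylstannyl)octa-2,6-dien-1-ol | C=C(C)[C@@H](O[Si](C)(C)C(C)(C)C)CC[C@](C/C=C(\[Sn](CCCC)(CCCC)CCCC)CO)(C)/C=C/COCc1ccc(OC)cc1 | intermediate
19 | tert-butyldimethylsilyl ether of 18 | C=C(C)[C@@H](O[Si](C)(C)C(C)(C)C)CC[C@](C/C=C(\[Sn](CCCC)(CCCC)CCCC)CO[Si](C)(C)C(C)(C)C)(C)/C=C/COCc1ccc(OC)cc1 | intermediate
20 | vinyllithium from 19 (C9-lithio, geometry retained) | C=C(C)[C@@H](O[Si](C)(C)C(C)(C)C)CC[C@](C/C=C(\[Li])CO[Si](C)(C)C(C)(C)C)(C)/C=C/COCc1ccc(OC)cc1 | intermediate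
21 | (2S,3E,6Z,9S,10E)-9-[(3S)-3-(tert-butyldimethylsilyloxy)-4-methylpent-4-en-1-yl]-6-[(tert-butyldimethylsilyloxy)methyl]-12-(4-methoxybenzyloxy)-9-methyl-2-(triethylsilyloxy)dodeca-3,6,10-trien-5-one | C=C(C)[C@@H](O[Si](C)(C)C(C)(C)C)CC[C@](C/C=C(\C(=O)/C=C/[C@H](C)O[Si](CC)(CC)CC)CO[Si](C)(C)C(C)(C)C)(C)/C=C/COCc1ccc(OC)cc1 | intermediate
22 | 12-hydroxy analogue of 21 (free O4–H) | C=C(C)[C@@H](O[Si](C)(C)C(C)(C)C)CC[C@](C/C=C(\C(=O)/C=C/[C@H](C)O[Si](CC)(CC)CC)CO[Si](C)(C)C(C)(C)C)(C)/C=C/CO | intermediate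
23 | (2E,4S,6Z,9E,11S)-4-[(3S)-3-(tert-butyldimethylsilyloxy)-4-methylpent-4-en-1-yl]-7-[(tert-butyldimethylsilyloxy)methyl]-4-methyl-8-oxo-11-(triethylsilyloxy)dodeca-2,6,9-trienal | C=C(C)[C@@H](O[Si](C)(C)C(C)(C)C)CC[C@](C/C=C(\C(=O)/C=C/[C@H](C)O[Si](CC)(CC)CC)CO[Si](C)(C)C(C)(C)C)(C)/C=C/C=O | intermediate
24 | ATPH-bound lithium dienolate of 23 (drawn without ATPH; enolate geometries not specified) | C=C(C)[C@@H](O[Si](C)(C)C(C)(C)C)CC[C@](C/C=C(\C(O[Li])=CC=C(C)O[Si](CC)(CC)CC)CO[Si](C)(C)C(C)(C)C)(C)/C=C/C=O | intermediate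
25 | (2Z,5S,6E,8R,9R,10E)-8-hydroxy-5-[(3S)-3-(tert-butyldimethylsilyloxy)-4-methylpent-4-en-1-yl]-2-[(tert-butyldimethylsilyloxy)methyl]-5,9-dimethyl-9-(triethylsilyloxy)cycloundeca-2,6,10-trien-1-one | C=C(C)[C@@H](O[Si](C)(C)C(C)(C)C)CC[C@]1(C)/C=C/[C@@H](O)[C@](C)(O[Si](CC)(CC)CC)/C=C/C(=O)/C(CO[Si](C)(C)C(C)(C)C)=C\C1 | intermediate
26 | 3-methylbut-2-enoyl chloride | CC(C)=CC(Cl)=O | starting material
27 | O4-(3-methylbut-2-enoyl) ester of 25 | C=C(C)[C@@H](O[Si](C)(C)C(C)(C)C)CC[C@]1(C)/C=C/[C@@H](OC(=O)C=C(C)C)[C@](C)(O[Si](CC)(CC)CC)/C=C/C(=O)/C(CO[Si](C)(C)C(C)(C)C)=C\C1 | intermediate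
28 | CNP0311723.1, (2Z,5S,6E,8R,9R,10E)-9-hydroxy-2-(hydroxymethyl)-5-[(3S)-3-hydroxy-4-methylpent-4-en-1-yl]-5,9-dimethyl-1-oxocycloundeca-2,6,10-trien-8-yl 3-methylbut-2-enoate | C=C(C)[C@@H](O)CC[C@]1(C)/C=C/[C@@H](OC(=O)C=C(C)C)[C@](C)(O)/C=C/C(=O)/C(CO)=C\C1 | target

Total step count: 19. Longest linear sequence: 16 steps (geraniol 8 to 28, steps 4 to 19).

Steps most likely to fail

Step 17. The base may remove a proton at C11 instead of C5, intermolecular aldol addition may outrun ring closure, or the facial discrimination with respect to C1 may be weak during C4–C5 bond formation. The fallback sets out from 23 and comes back at 25; it closes the same bond as a Lewis-base-catalysed vinylogous Mukaiyama aldol reaction under reagent control. 23 is treated with t-BuMe2SiOTf and Et3N (CH2Cl2, −78 °C) to give the C8 tert-butyldimethylsilyl dienol ether F1, whose regiochemistry can be verified before the ring is closed. Slow addition of F1 to SiCl4 and a chiral bisphosphoramide (CH2Cl2, −78 °C) should give the trichlorosilyl ether of 25, the catalyst-bound trichlorosilyl cation selecting the aldehyde face, and aqueous NaHCO3 work-up returns to the route at 25.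

Step 9. Markovnikov oxidation to the methyl ketone, or palladium-induced oxidation and migration of the C2=C3 allylic ether alkene, may compete. The fallback sets out from 13 and comes back at 14; it uses rhodium-catalysed hydroboration, which discriminates the monosubstituted vinyl group from the 1,1-disubstituted isopropenyl group. RhCl(PPh3)3 and catecholborane in THF, then NaOH/H2O2, should give the primary alcohol F2, and oxidation of F2 with Dess–Martin periodinane returns to the route at 14.

Step 14. The 2-lithioallyl silyl ether 20 may lose silyloxide (allene formation) before it is acylated, or add in conjugate fashion to the unsaturated amide. The fallback sets out from 19 and 5 and comes back at 21; it is a Nozaki–Hiyama–Kishi coupling that avoids the organolithium. Iododestannylation of 19 (I2, CH2Cl2, 0 °C) should give the vinyl iodide F3 with retention of geometry, and reduction of 5 (i-Bu2AlH, THF, −78 °C) the enal F4. CrCl2 with catalytic NiCl2 in DMSO joins F3 and F4 to the bis-allylic alcohol F5 (both C8 epimers serve), and Dess–Martin periodinane oxidation of F5 returns to the route at 21.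

Further compounds
F1 | step 17 | C8 tert-butyldimethylsilyl dienol ether of 23 (C7=C8 and C5=C6 enol ether bonds, geometries not specified) | C=C(C)[C@@H](O[Si](C)(C)C(C)(C)C)CC[C@](C/C=C(\C(O[Si](C)(C)C(C)(C)C)=CC=C(C)O[Si](CC)(CC)CC)CO[Si](C)(C)C(C)(C)C)(C)/C=C/C=O
F2 | step 9 | (3S,4E)-3-[(3S)-3-(tert-butyldimethylsilyloxy)-4-methylpent-4-en-1-yl]-6-(4-methoxybenzyloxy)-3-methylhex-4-en-1-ol | C=C(C)[C@@H](O[Si](C)(C)C(C)(C)C)CC[C@](CCO)(C)/C=C/COCc1ccc(OC)cc1
F3 | step 14 | (2Z)-2-iodo analogue of 19 (iodine in place of tin on C9) | C=C(C)[C@@H](O[Si](C)(C)C(C)(C)C)CC[C@](C/C=C(\I)CO[Si](C)(C)C(C)(C)C)(C)/C=C/COCc1ccc(OC)cc1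
F4 | step 14 | (2E,4S)-4-(triethylsilyloxy)pent-2-enal | O=C/C=C/[C@H](C)O[Si](CC)(CC)CC
F5 | step 14 | C8 carbinol corresponding to 21 (both C8 epimers) | C=C(C)[C@@H](O[Si](C)(C)C(C)(C)C)CC[C@](C/C=C(\C(O)/C=C/[C@H](C)O[Si](CC)(CC)CC)CO[Si](C)(C)C(C)(C)C)(C)/C=C/COCc1ccc(OC)cc1
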